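Readings and results are calculated with made-up constants, noise included.

The amounts first: the flask called eta got 1.0 M of starting material, 2.50 M of coupling partner and 0.300 M of protic impurity at −20 °C, and it has been followed up to 4.0 h. The delta run had the same charge but was colder.

| flask | starting material | coupling partner | protic impurity | temperature | remark | time |
|---|---|---|---|---|---|---|
| eta | 1 M | 2.5 M | 0.30 M | −20 °C | the very flask that is asked about, followed so far |  |
| delta | 1 M | 2.5 M | 0.30 M | −35 °C | run made earlier |  |
| flask | 1.0 M | 2.50 M | 0.300 M | −20 °C |  | 4.0 h |

- eta (time / min: target / %, starting material / %): 20.0: 27.5, 0; 40.0: 34.0, 0.2; 90.0: 37.0, 0; 240: 32.4, 0.7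
- delta (time / min: target / %, starting material / %): 40.0: 7.1, 0.4; 80.0: 11.6, 0.8; 180: 17.3, 0; 480: 19.5, 0

(standard deviation of a reading: 0.5 percentage points)

- north-west: at 4.0 h take out 90 % of the target then present, then wait 80 min
- south-east: at 4.0 h raise the temperature by 10 K, then wait 80 min
- north: change nothing and wait 80 min more

- target, in percent of the starting material first charged, at 4.0 h
- the option that brings most further target ("none" if no option brings more than 2 percentage points) (north-west / south-east / north / none)
- target present, with what was taken out counted in, in percent of the starting material first charged, after north-west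
- target present, with what was taken out counted in, in percent of the starting material first charged, after south-east

- target taken out counts as made

Two chemists read these runs. In both, the starting material never reads above 0.8 %, yet target goes on climbing afterwards, so something unseen stands between them.

The first chemist holds that this store is still feeding target. Delta still rose from 17.3 % to 19.5 % between 180 min and 480 min. At 40.0 min, eta read 4.79 times as much target as delta, so this chemist would warm the flask.

The second chemist answers that eta fell by 4.6 percentage points after 90.0 min, against a scatter of 0.5 points, so eta's target is now being lost.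

My own reckoning compares two rates at one moment, 4.0 h. Eta gained 6.5 points in the 20.0 min after 20.0 min, but 3 points in the 50.0 min after 40.0 min. Read from these gains, the feed halves every 14.4 min. That makes 12.2 halvings by 4.0 h.

Eta's readings after the peak give 8.85 × 10⁻⁴ min⁻¹ for the drain, the share of target lost each minute. At 4.0 h the feed is far smaller than the drain on 32.4 % of target, and the gap widens with time. Waiting 80 min should therefore cost 2.2 points.

The forecast sides with the second chemist: “nothing remains to feed target”. It gives 32.4 % now, none as the best option, 32.2 % after north-west and 25.5 % after south-east. Its cost of waiting, about 2.5 points, is a little above mine.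

The flask gives 32.9 %, 32.7 % after north-west and 25.0 % after south-east, and the best option is none.

    starting material → intermediate A (k = 0.590 min⁻¹, Ea = 77.0 kJ mol⁻¹)
    coupling partner + intermediate A → target (k = 0.0370 L mol⁻¹ min⁻¹, Ea = 54.0 kJ mol⁻¹)
    starting material + coupling partner → intermediate B (k = 0.410 L mol⁻¹ min⁻¹, Ea = 47.0 kJ mol⁻¹)
    intermediate B ⇌ intermediate C (K = 3.00, k = 0.0100 min⁻¹, Ea = 88.0 kJ mol⁻¹, ΔH = −34.0 kJ mol⁻¹)
    intermediate B ⇌ intermediate D (K = 1.20, k = 0.740 min⁻¹, Ea = 67.0 kJ mol⁻¹, ΔH = −37.0 kJ mol⁻¹)
    intermediate D ⇌ intermediate E (K = 42.0, k = 0.150 min⁻¹, Ea = 71.0 kJ mol⁻¹, ΔH = −58.0 kJ mol⁻¹)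
    intermediate E → decomposed reagent (k = 0.110 min⁻¹, Ea = 78.0 kJ mol⁻¹)
    target → over-reaction product (k = 6.50 × 10⁻⁴ min⁻¹, Ea = 92.0 kJ mol⁻¹)
    starting material + protic impurity → quenched substrate (k = 0.230 L mol⁻¹ min⁻¹, Ea = 40.0 kJ mol⁻¹)
    (constants at −20 °C)

Intermediate A, which feeds target, stands at 0 % at 240 min. With 10.0 % of the target left in the flask, the drain predicts a loss of 0.22 points after north-west; the flask loses 0.17 points. The first chemist's view belongs where intermediate A lasts. In the neighbour with 1.0 M of coupling partner, 6.79 % of it stands beside 47.1 % of target at 240 min, and by the constants above the feed there comes to 1.07 times the loss of target.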